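**Plan**

- Retrosynthesis: ring C (O1, C2, C3, C4) is opened at O1–C2 (phenol plus primary alcohol), the C2–O bond is traced back to a C2–B bond, and C3 is then freed of C2 (C2–C3) and of ring B (C3–C1').
- Enabling feature: C3 carries only H, C4, C2 and C1' of ring B. It can therefore serve as a chiral carbenoid carbon (the α-lithiated ester of the ring A 2-arylethanol) onto which boron delivers first ring B and then the C2 methylene.
- Forward, ring A fragment: 2,4,6-trihydroxybenzaldehyde is silylated, an allyl ether/Claisen shift places the C6 side chain, and O-methylation, allyl-to-prenyl metathesis and one-carbon homologation give the arylethyl benzoate.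
- Forward, ring B fragment: resorcinol is converted into the boronate by two directed lithiations.
- Assembly: both fragments and bromochloromethane are joined in one flask (C3–C1', then C2–C3). Ring C, the only ring that is made, is closed last through O1.
- Stereochemistry: C3, the only stereocentre, comes from removal of one enantiotopic α-proton by s-BuLi/(−)-sparteine. Both boron 1,2-shifts are stereospecific and no later step touches C3.

Key step: step 12

Remark on the chemistry: isoflavan numbering is used and the target is the (3R) enantiomer. A 2,4,6-triisopropylbenzoate is chosen as the activating group of the ring A arylethanol because its boron ate complexes with aryl pinacol boronates rearrange without a Lewis acid, which keeps the flask compatible with chloromethyllithium.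

Abbreviations: prenyl = 3-methylbut-2-en-1-yl; ArA = 2-methoxy-3-prenyl-4,6-bis(triisopropylsilyloxy)phenyl; ArB = 2,4-bis(methoxymethoxy)-3-prenylphenyl; TIB = 2,4,6-triisopropylbenzoyl; pin = pinacolato.

**Ring A fragment**

Step 1
Reactants: 1 2,4,6-trihydroxybenzaldehyde
Product: 2 2-hydroxy-4,6-bis(triisopropylsilyloxy)benzaldehyde
Conditions: TIPSCl (2.05 equiv), imidazole, DMF, 0 °C → rt
Reagents that add atoms: triisopropylsilyl chloride, CC(C)[Si](Cl)(C(C)C)C(C)C
Why: Phenol silylation with a bulky chlorosilane should take the para hydroxyl and one ortho hydroxyl, while the last ortho hydroxyl stays free because it is hydrogen-bonded to the formyl oxygen.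

Step 2
Reactants: 2 2-hydroxy-4,6-bis(triisopropylsilyloxy)benzaldehyde
Product: 3 2-(allyloxy)-4,6-bis(triisopropylsilyloxy)benzaldehyde
Conditions: allyl bromide, K2CO3, acetone, reflux
Reagents that add atoms: allyl bromide, C=CCBr
Why: Williamson O-alkylation of the only free phenol with a reactive allylic halide; carbonate in dry acetone should leave the aryl TIPS ethers intact.

Step 3
Reactants: 3 2-(allyloxy)-4,6-bis(triisopropylsilyloxy)benzaldehyde
Product: 4 3-allyl-2-hydroxy-4,6-bis(triisopropylsilyloxy)benzaldehyde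
Conditions: PhNEt2, 190 °C
Reagents that add atoms: none
Why: Aromatic Claisen rearrangement ([3,3] shift, then enolisation); C3 is the only ortho position of the allyl ether that carries hydrogen, so the allyl group should land between the future methoxy oxygen and the C4 silyloxy group.

Step 4
Reactants: 4 3-allyl-2-hydroxy-4,6-bis(triisopropylsilyloxy)benzaldehyde
Product: 5 3-allyl-2-methoxy-4,6-bis(triisopropylsilyloxy)benzaldehyde
Conditions: MeI, K2CO3, acetone, 50 °C (sealed)
Reagents that add atoms: iodomethane, CI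
Why: Williamson methylation of the hydrogen-bonded phenol, the only acidic group present.

Step 5
Reactants: 5 3-allyl-2-methoxy-4,6-bis(triisopropylsilyloxy)benzaldehyde
Product: 6 2-methoxy-3-prenyl-4,6-bis(triisopropylsilyloxy)benzaldehyde
Conditions: 2-methylbut-2-ene (large excess), second-generation Grubbs catalyst RuCl2(=CHPh)(H2IMes)(PCy3) (5 mol %), CH2Cl2, 40 °C
Reagents that add atoms: 2-methylbut-2-ene, CC=C(C)C
Why: Olefin cross-metathesis of a terminal alkene with excess 2-methylbut-2-ene transfers an isopropylidene unit (the standard allyl-to-prenyl conversion); aldehyde and silyl ethers are inert to the ruthenium carbene.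

Step 6
Reactants: 6 2-methoxy-3-prenyl-4,6-bis(triisopropylsilyloxy)benzaldehyde
Product: 7 1-ethenyl-2-methoxy-3-prenyl-4,6-bis(triisopropylsilyloxy)benzene
Conditions: Ph3PCH3Br, KOt-Bu, THF, 0 °C → rt
Reagents that add atoms: methyltriphenylphosphonium bromide, C[P+](c1ccccc1)(c1ccccc1)c1ccccc1.[Br-]
Why: Wittig methylenation; the small unstabilised ylide should reach the di-ortho-substituted aldehyde, and the new CH2 becomes C3 of the target.

Step 7
Reactants: 7 1-ethenyl-2-methoxy-3-prenyl-4,6-bis(triisopropylsilyloxy)benzene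
Product: 9 2-ArA-ethan-1-ol, via B-alkyl-9-BBN adduct 8 (not isolated)
Conditions: 9-BBN, THF, 0 °C → rt; then NaBO3·4H2O, H2O, rt
Reagents that add atoms: sodium perborate tetrahydrate, [Na+].[O-]B1OO1.O.O.O.O
Why: Anti-Markovnikov hydroboration–oxidation; 9-BBN adds to the monosubstituted styrenyl alkene far faster than to the trisubstituted prenyl alkene and puts boron on the terminal carbon, and perborate oxidises the C–B bond without harming aryl silyl ethers.

Step 8
Reactants: 9 2-ArA-ethan-1-ol
Product: 10 2-ArA-ethyl 2,4,6-triisopropylbenzoate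
Conditions: 2,4,6-triisopropylbenzoic acid, PPh3, DIAD, THF, 0 °C → rt
Reagents that add atoms: 2,4,6-triisopropylbenzoic acid, CC(C)c1cc(C(C)C)c(C(=O)O)c(C(C)C)c1
Why: Mitsunobu esterification of a primary alcohol with a hindered benzoic acid, the usual entry to primary TIB esters.

**Ring B fragment**

Step 9
Reactants: 11 resorcinol
Product: 12 1,3-bis(methoxymethoxy)benzene
Conditions: MOMCl, i-Pr2NEt, CH2Cl2, 0 °C → rt
Reagents that add atoms: chloromethyl methyl ether, COCCl
Why: Acetal protection of both phenols by alkylation with a chloromethyl ether.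

Step 10
Reactants: 12 1,3-bis(methoxymethoxy)benzene
Product: 14 1,3-bis(methoxymethoxy)-2-prenylbenzene, via 2-lithio arene 13 (not isolated)
Conditions: n-BuLi, THF, 0 °C → rt; CuI (10 mol %), prenyl bromide, −20 °C → rt
Reagents that add atoms: 1-bromo-3-methylbut-2-ene, CC(C)=CCBr
Why: Directed ortho-metalation at the position flanked by both MOM ethers, then copper-catalysed SN2 allylation of the aryllithium at the primary carbon of prenyl bromide.

Step 11
Reactants: 14 1,3-bis(methoxymethoxy)-2-prenylbenzene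
Product: 16 ArB-B(pin), via 4-lithio arene 15 (not isolated)
Conditions: s-BuLi, TMEDA, THF, −78 °C; i-PrOBpin, −78 °C → rt
Reagents that add atoms: 2-isopropoxy-4,4,5,5-tetramethyl-1,3,2-dioxaborolane, CC(C)OB1OC(C)(C)C(C)(C)O1
Why: Directed ortho-metalation next to a MOM ether followed by electrophilic borylation; at −78 °C the base bound to the acetal oxygen should remove the adjacent ring proton faster than the benzylic–allylic CH2 protons.

**Fragment union and endgame**

Step 12
Reactants: 10 2-ArA-ethyl 2,4,6-triisopropylbenzoate, 16 ArB-B(pin), 17 bromochloromethane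
Product: 22 pinacol (R)-[2-ArB-3-ArA-propyl]boronate, via lithiated benzoate 18 (not isolated), via aryl boron ate complex 19 (not isolated), via secondary boronic ester 20 (not isolated), via chloromethyl boron ate complex 21 (not isolated)
Conditions: 10 (1.3 equiv), (−)-sparteine, s-BuLi (1.2 equiv), Et2O, −78 °C, 5 h; 16 (1.0 equiv), −78 °C, 1 h, then 35 °C; cool to −78 °C, THF, 17, n-BuLi, then rt
Reagents that add atoms: none
Why: The s-BuLi·(−)-sparteine complex, held by the ester carbonyl, removes the pro-S hydrogen α to oxygen to give the configurationally stable (S)-lithio benzoate 18, which adds to the boron of 16 with retention (ate complex 19), and on warming ring B shifts from boron to carbon anti to the departing triisopropylbenzoate with inversion, forming C3–C1' in the (R)-boronate 20. Chloromethyllithium, made from 17 and n-BuLi at −78 °C, then adds to 20 (ate complex 21) and C3 migrates with retention as chloride leaves, forming C2–C3 and leaving boron on C2 (Matteson homologation). The closest known reactions are the lithiation–borylation of primary alkyl 2,4,6-triisopropylbenzoates with aryl pinacol boronates and the chloromethyllithium homologation of secondary benzylic pinacol boronates, also run one after the other without isolation in iterative homologations. No ring is closed in this step. The one new stereocentre, C3, is fixed by the chiral diamine in the deprotonation and carried through two stereospecific 1,2-shifts. The step needs α-oxygen deprotonation to win over benzylic or ring metalation and needs a single CH2 insertion: the carbonyl-directed base, the non-coordinating TIPS ethers on the electron-rich ring A and the absence of free s-BuLi when 16 is added secure the first, and ate complex 21 forms at −78 °C but rearranges only on warming, after surplus carbenoid has decomposed, which secures the second.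

Step 13
Reactants: 22 pinacol (R)-[2-ArB-3-ArA-propyl]boronate
Product: 23 (2R)-2-ArB-3-ArA-propan-1-ol
Conditions: NaBO3·4H2O, THF/H2O (1:1), rt
Reagents that add atoms: sodium perborate tetrahydrate, [Na+].[O-]B1OO1.O.O.O.O
Why: Perborate oxidation of a primary C–B bond gives the primary alcohol that supplies the C2–O bond; the mild base should spare aryl silyl ethers, MOM acetals and both prenyl alkenes.

Step 14
Reactants: 23 (2R)-2-ArB-3-ArA-propan-1-ol
Product: 24 4-[(2R)-2-ArB-3-hydroxypropyl]-5-methoxy-6-prenylbenzene-1,3-diol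
Conditions: TBAF, THF, 0 °C
Reagents that add atoms: none
Why: Fluoride cleavage of both aryl TIPS ethers; MOM acetals are inert to fluoride, so only the ring A phenols are released.

Step 15
Reactants: 24 4-[(2R)-2-ArB-3-hydroxypropyl]-5-methoxy-6-prenylbenzene-1,3-diol
Product: 25 (3R)-3-ArB-5-methoxy-6-prenyl-3,4-dihydro-2H-chromen-7-ol
Conditions: PPh3, DIAD, THF (0.01 M), 0 °C → rt
Reagents that add atoms: none
Why: Intramolecular Mitsunobu etherification (6-exo closure of ring C through O1); only the phenol ortho to the side chain can reach the activated primary carbon, the ring B phenols are masked, and C3 is not a reacting centre so its configuration is kept.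

Step 16
Reactants: 25 (3R)-3-ArB-5-methoxy-6-prenyl-3,4-dihydro-2H-chromen-7-ol
Product: 26 licoricidin
Conditions: HCl (3 M aq), MeOH, 40 °C
Reagents that add atoms: none
Why: Acid-catalysed acetal cleavage (transacetalisation to dimethoxymethane); dilute acid at moderate temperature should remove aryl MOM ethers faster than it protonates the prenyl alkenes.

**Compound list**

1 | 2,4,6-trihydroxybenzaldehyde | O=Cc1c(O)cc(O)cc1O | starting material
2 | 2-hydroxy-4,6-bis(triisopropylsilyloxy)benzaldehyde | O=Cc1c(O)cc(O[Si](C(C)C)(C(C)C)C(C)C)cc1O[Si](C(C)C)(C(C)C)C(C)C | intermediate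
3 | 2-(allyloxy)-4,6-bis(triisopropylsilyloxy)benzaldehyde | O=Cc1c(OCC=C)cc(O[Si](C(C)C)(C(C)C)C(C)C)cc1O[Si](C(C)C)(C(C)C)C(C)C | intermediate
4 | 3-allyl-2-hydroxy-4,6-bis(triisopropylsilyloxy)benzaldehyde | O=Cc1c(O)c(CC=C)c(O[Si](C(C)C)(C(C)C)C(C)C)cc1O[Si](C(C)C)(C(C)C)C(C)C | intermediate
5 | 3-allyl-2-methoxy-4,6-bis(triisopropylsilyloxy)benzaldehyde | O=Cc1c(OC)c(CC=C)c(O[Si](C(C)C)(C(C)C)C(C)C)cc1O[Si](C(C)C)(C(C)C)C(C)C | intermediate
6 | 2-methoxy-3-(3-methylbut-2-en-1-yl)-4,6-bis(triisopropylsilyloxy)benzaldehyde | O=Cc1c(OC)c(CC=C(C)C)c(O[Si](C(C)C)(C(C)C)C(C)C)cc1O[Si](C(C)C)(C(C)C)C(C)C | intermediate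
7 | 1-ethenyl-2-methoxy-3-(3-methylbut-2-en-1-yl)-4,6-bis(triisopropylsilyloxy)benzene | C=Cc1c(OC)c(CC=C(C)C)c(O[Si](C(C)C)(C(C)C)C(C)C)cc1O[Si](C(C)C)(C(C)C)C(C)C | intermediate
8 | 9-(2-ArA-ethyl)-9-borabicyclo[3.3.1]nonane | COc1c(CC=C(C)C)c(O[Si](C(C)C)(C(C)C)C(C)C)cc(O[Si](C(C)C)(C(C)C)C(C)C)c1CCB1C2CCCC1CCC2 | intermediate
9 | 2-[2-methoxy-3-(3-methylbut-2-en-1-yl)-4,6-bis(triisopropylsilyloxy)phenyl]ethan-1-ol | COc1c(CC=C(C)C)c(O[Si](C(C)C)(C(C)C)C(C)C)cc(O[Si](C(C)C)(C(C)C)C(C)C)c1CCO | intermediate
10 | 2-[2-methoxy-3-(3-methylbut-2-en-1-yl)-4,6-bis(triisopropylsilyloxy)phenyl]ethyl 2,4,6-triisopropylbenzoate | COc1c(CC=C(C)C)c(O[Si](C(C)C)(C(C)C)C(C)C)cc(O[Si](C(C)C)(C(C)C)C(C)C)c1CCOC(=O)c1c(C(C)C)cc(C(C)C)cc1C(C)C | intermediate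
11 | resorcinol (benzene-1,3-diol) | Oc1cccc(O)c1 | starting material
12 | 1,3-bis(methoxymethoxy)benzene | COCOc1cccc(OCOC)c1 | intermediate
13 | [2,6-bis(methoxymethoxy)phenyl]lithium | COCOc1cccc(OCOC)c1[Li] | intermediate
14 | 1,3-bis(methoxymethoxy)-2-(3-methylbut-2-en-1-yl)benzene | COCOc1cccc(OCOC)c1CC=C(C)C | intermediate
15 | [2,4-bis(methoxymethoxy)-3-(3-methylbut-2-en-1-yl)phenyl]lithium | COCOc1ccc([Li])c(OCOC)c1CC=C(C)C | intermediate
16 | 2-[2,4-bis(methoxymethoxy)-3-(3-methylbut-2-en-1-yl)phenyl]-4,4,5,5-tetramethyl-1,3,2-dioxaborolane | CC1(C)OB(OC1(C)C)c1ccc(OCOC)c(CC=C(C)C)c1OCOC | intermediate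
17 | bromochloromethane | ClCBr | starting material
18 | (1S)-1-lithio-2-ArA-ethyl 2,4,6-triisopropylbenzoate, present as its (−)-sparteine complex | COc1c(CC=C(C)C)c(O[Si](C(C)C)(C(C)C)C(C)C)cc(O[Si](C(C)C)(C(C)C)C(C)C)c1C[C@H]([Li])OC(=O)c1c(C(C)C)cc(C(C)C)cc1C(C)C | intermediate
19 | lithium (S)-[1-(TIB-oxy)-2-ArA-ethyl](ArB)(pinacolato)borate | COc1c(CC=C(C)C)c(O[Si](C(C)C)(C(C)C)C(C)C)cc(O[Si](C(C)C)(C(C)C)C(C)C)c1C[C@H]([B-]1(OC(C)(C)C(C)(C)O1)c1ccc(OCOC)c(CC=C(C)C)c1OCOC)OC(=O)c1c(C(C)C)cc(C(C)C)cc1C(C)C.[Li+] | intermediate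
20 | 2-[(1R)-1-ArB-2-ArA-ethyl]-4,4,5,5-tetramethyl-1,3,2-dioxaborolane | COc1c(CC=C(C)C)c(O[Si](C(C)C)(C(C)C)C(C)C)cc(O[Si](C(C)C)(C(C)C)C(C)C)c1C[C@H](c1ccc(OCOC)c(CC=C(C)C)c1OCOC)B1OC(C)(C)C(C)(C)O1 | intermediate
21 | lithium (chloromethyl)[(1R)-1-ArB-2-ArA-ethyl](pinacolato)borate | COc1c(CC=C(C)C)c(O[Si](C(C)C)(C(C)C)C(C)C)cc(O[Si](C(C)C)(C(C)C)C(C)C)c1C[C@H](c1ccc(OCOC)c(CC=C(C)C)c1OCOC)[B-]1(CCl)OC(C)(C)C(C)(C)O1.[Li+] | intermediate
22 | 2-[(2R)-2-ArB-3-ArA-propyl]-4,4,5,5-tetramethyl-1,3,2-dioxaborolane | COc1c(CC=C(C)C)c(O[Si](C(C)C)(C(C)C)C(C)C)cc(O[Si](C(C)C)(C(C)C)C(C)C)c1C[C@H](c1ccc(OCOC)c(CC=C(C)C)c1OCOC)CB1OC(C)(C)C(C)(C)O1 | intermediate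
23 | (2R)-2-[2,4-bis(methoxymethoxy)-3-(3-methylbut-2-en-1-yl)phenyl]-3-[2-methoxy-3-(3-methylbut-2-en-1-yl)-4,6-bis(triisopropylsilyloxy)phenyl]propan-1-ol | COc1c(CC=C(C)C)c(O[Si](C(C)C)(C(C)C)C(C)C)cc(O[Si](C(C)C)(C(C)C)C(C)C)c1C[C@H](c1ccc(OCOC)c(CC=C(C)C)c1OCOC)CO | intermediate
24 | 4-{(2R)-2-[2,4-bis(methoxymethoxy)-3-(3-methylbut-2-en-1-yl)phenyl]-3-hydroxypropyl}-5-methoxy-6-(3-methylbut-2-en-1-yl)benzene-1,3-diol | COc1c(CC=C(C)C)c(O)cc(O)c1C[C@H](c1ccc(OCOC)c(CC=C(C)C)c1OCOC)CO | intermediate
25 | (3R)-3-[2,4-bis(methoxymethoxy)-3-(3-methylbut-2-en-1-yl)phenyl]-5-methoxy-6-(3-methylbut-2-en-1-yl)-3,4-dihydro-2H-chromen-7-ol | COc1c(CC=C(C)C)c(O)cc2c1C[C@H](c1ccc(OCOC)c(CC=C(C)C)c1OCOC)CO2 | intermediate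
26 | licoricidin, (3R)-3-[2,4-dihydroxy-3-(3-methylbut-2-en-1-yl)phenyl]-5-methoxy-6-(3-methylbut-2-en-1-yl)-3,4-dihydro-2H-chromen-7-ol | COc1c(CC=C(C)C)c(O)cc2c1C[C@H](c1ccc(O)c(CC=C(C)C)c1O)CO2 | target

**Step count and risks**

Total step count: 16. Longest linear sequence: 13 steps (steps 1–8 and 12–16, from 2,4,6-trihydroxybenzaldehyde); the ring B branch (steps 9–11) has 3 steps.

Steps most likely to fail:

1. Step 12. Deprotonation of the hindered benzoate may be incomplete, capture of the ortho-substituted boronate may be slow while the diamine is present, the ortho silyl group may drift to the carbanion if the organolithium stands too long, and first-stage by-products may consume the carbenoid so that methylene insertion is incomplete or doubled. Fallback, setting out from 10: after the same s-BuLi/(−)-sparteine deprotonation the anion is quenched with Me3SnCl (retention) to give the (1S)-1-(trimethylstannyl)-2-ArA-ethyl 2,4,6-triisopropylbenzoate F1, which is purified and checked for enantiomeric purity. Tin–lithium exchange with n-BuLi (Et2O, −78 °C, minutes, retention) regenerates 18 without diamine; 16 is added and the mixture warmed, and the secondary boronate 20 is now isolated. Purified 20 is homologated separately with 17/n-BuLi in THF (−78 °C → rt), which returns the route at 22.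

2. Step 16. Protonation of the prenyl alkenes during acetal cleavage may lead to ring closure of the ortho-prenylphenols to 2,2-dimethylchromans or to addition of methanol. Fallback, setting out from 25: TMSOTf with 2,2'-bipyridyl in CH2Cl2 at 0 °C exchanges the aryl MOM groups for silyl groups without a Brønsted acid (the free 7-OH is silylated as well) and gives the 7,2',4'-tris(trimethylsilyl) ether of licoricidin F2. Stirring with water or K2CO3/MeOH at rt then cleaves the aryl TMS ethers and returns the route at 26.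

3. Step 11. The base may deprotonate the doubly activated benzylic–allylic CH2 of the prenyl group instead of the ring, or metalation may stall. Fallback, setting out from 14: electrophilic bromination with NBS in MeCN at 0 °C (para to one MOM ether, ortho to the other) gives 1-bromo-2,4-bis(methoxymethoxy)-3-(3-methylbut-2-en-1-yl)benzene F3. Bromine–lithium exchange with n-BuLi (THF, −78 °C), far faster than any deprotonation, gives 15, and i-PrOBpin then returns the route at 16.

**Further compounds**

F1 | step 12 | (1S)-1-(trimethylstannyl)-2-[2-methoxy-3-(3-methylbut-2-en-1-yl)-4,6-bis(triisopropylsilyloxy)phenyl]ethyl 2,4,6-triisopropylbenzoate | COc1c(CC=C(C)C)c(O[Si](C(C)C)(C(C)C)C(C)C)cc(O[Si](C(C)C)(C(C)C)C(C)C)c1C[C@H]([Sn](C)(C)C)OC(=O)c1c(C(C)C)cc(C(C)C)cc1C(C)C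
F2 | step 16 | (3R)-3-[2,4-bis(trimethylsilyloxy)-3-(3-methylbut-2-en-1-yl)phenyl]-5-methoxy-6-(3-methylbut-2-en-1-yl)-7-(trimethylsilyloxy)-3,4-dihydro-2H-chromene | COc1c(CC=C(C)C)c(O[Si](C)(C)C)cc2c1C[C@H](c1ccc(O[Si](C)(C)C)c(CC=C(C)C)c1O[Si](C)(C)C)CO2
F3 | step 11 | 1-bromo-2,4-bis(methoxymethoxy)-3-(3-methylbut-2-en-1-yl)benzene | COCOc1ccc(Br)c(OCOC)c1CC=C(C)C
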